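**Strategy.** Locants: seven-membered ring C1, C5–C10 (methyls on C5 and C10, side chain C2–C4 on C1), lactone C11–C13 fused at C7/C8. The ring is cut into C1–C5–C6 and C7–C10. The C5=C6 alkene and the C8 oxygen, skipped across C7, mark a cyclohepta-1,4-diene, the product of a cis-divinylcyclopropane Cope rearrangement. A gold vinylcarbenoid, released from a propargylic acetate by 1,2-acyloxy shift, adds to the enol ether of a 2-siloxy (Z,Z)-diene; the cyclopropane ring-expands in the same flask, which joins C6–C7 and C1–C10 and sets C7, C1 and C10. The precursors are an acyclic alkynyl acetate and an acyclic dienoate.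

Key step: step 7

Remark: the sense of facial induction of the chiral digold catalyst in step 7 cannot be predicted with certainty. The ligand antipode found to furnish 13 is the one used. Because C2 is already fixed from the chiral pool, the minor facial isomer is a diastereomer and should be removable by chromatography. C12 is the lactone carbonyl, C13 the exocyclic methylene, C14 the methyl on C10, C15 the methyl on C5.

**Step 1**
Reactants: 1 (S)-butane-1,2,4-triol
Product: 2 [(2S,4S)-2-phenyl-1,3-dioxan-4-yl]methanol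
Conditions: PhCH(OMe)2, camphorsulfonic acid (cat.), CH2Cl2, rt
Reagents that add atoms: benzaldehyde dimethyl acetal, COC(OC)c1ccccc1
Why: Acid-catalysed transacetalisation under thermodynamic control should favour the six-membered 2,4-O-benzylidene acetal with both substituents equatorial (acetal carbon set cis by equilibration), which masks the C2 and C4 oxygens in one group and leaves the C2 stereocentre of 1 untouched.

**Step 2**
Reactants: 2 [(2S,4S)-2-phenyl-1,3-dioxan-4-yl]methanol
Product: 3 (2S,4S)-2-phenyl-1,3-dioxane-4-carbaldehyde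
Conditions: PhI(OAc)2, TEMPO (cat.), CH2Cl2, rt
Reagents that add atoms: none
Why: Oxoammonium-mediated oxidation of a primary alcohol stops at the aldehyde under near-neutral conditions, so the alpha-alkoxy stereocentre should not epimerise.

**Step 3**
Reactants: 3 (2S,4S)-2-phenyl-1,3-dioxane-4-carbaldehyde
Product: 5 1-[(2S,4S)-2-phenyl-1,3-dioxan-4-yl]prop-2-yn-1-yl acetate (both carbinol epimers), via bromomagnesium propargylic alkoxide 4 (not isolated)
Conditions: HC≡CMgBr, THF, −78 → 0 °C; then Ac2O, DMAP (cat.), 0 °C → rt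
Reagents that add atoms: ethynylmagnesium bromide, C#C[Mg]Br; acetic anhydride, CC(=O)OC(C)=O
Why: Grignard addition to the aldehyde and in-situ acetylation of the alkoxide give the propargylic acetate; the new carbinol centre (future C1) is deliberately left uncontrolled because it becomes sp2 in step 7.

**Step 4**
Reactants: 6 methyl 4-chloro-4-oxobutanoate; 7 propyne
Product: 8 methyl 4-oxohept-5-ynoate
Conditions: PdCl2(PPh3)2 (cat.), CuI (cat.), Et3N, THF, rt
Reagents that add atoms: none
Why: Acyl Sonogashira coupling of an acid chloride with a terminal alkyne gives the ynone directly and leaves the methyl ester untouched.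

**Step 5**
Reactants: 8 methyl 4-oxohept-5-ynoate
Product: 9 methyl (5Z)-4-oxohept-5-enoate
Conditions: H2 (1 atm), Pd/CaCO3 poisoned with Pb(OAc)2 (Lindlar catalyst), quinoline, EtOAc, 0 °C
Reagents that add atoms: none
Why: Syn semihydrogenation on the poisoned palladium surface should stop at the (Z)-enone, which fixes the geometry that later becomes the C10 configuration.

**Step 6**
Reactants: 9 methyl (5Z)-4-oxohept-5-enoate
Product: 10 methyl (3Z,5Z)-4-[(tert-butyldimethylsilyl)oxy]hepta-3,5-dienoate
Conditions: TBSOTf, Et3N, CH2Cl2, −78 °C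
Reagents that add atoms: tert-butyldimethylsilyl trifluoromethanesulfonate, CC(C)(C)[Si](C)(C)OS(=O)(=O)C(F)(F)F
Why: Soft enolisation at the only ketone alpha-CH2 gives the cross-conjugated 2-siloxydiene; the (Z)-enol ether (CH2CO2Me cis to OSi) is favoured by allylic 1,3-strain against the cis-propenyl group, and the low temperature is meant to preserve the (Z)-propenyl geometry.

**Step 7**
Reactants: 5 1-[(2S,4S)-2-phenyl-1,3-dioxan-4-yl]prop-2-yn-1-yl acetate; 10 methyl (3Z,5Z)-4-[(tert-butyldimethylsilyl)oxy]hepta-3,5-dienoate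
Product: 13 methyl 2-[3-acetoxy-5-methyl-4-[(2S,4S)-2-phenyl-1,3-dioxan-4-yl]-7-(tert-butyldimethylsilyloxy)cyclohepta-2,6-dien-1-yl]acetate (ring positions 1/4/5 = C7/C1/C10; C7 and C1 substituents cis and C10 methyl trans to both), via gold vinylcarbenoid 11 (not isolated), via cis-divinylcyclopropane 12 (not isolated)
Conditions: DTBM-SEGPHOS(AuCl)2 (2.5 mol %; as the single enantiomer that leads to 13), AgSbF6 (5 mol %), ClCH2CH2Cl, −20 °C → rt; then 60–80 °C in the same flask
Reagents that add atoms: none
Why: Cationic monovalent gold triggers a 1,2-acetoxy shift in either carbinol epimer of 5 to give one (Z)-configured vinylcarbenoid 11 (stereoconvergent); its carbene carbon C6 is attacked by C7, the nucleophilic terminus of the C8 silyl enol ether of 10, and closes to cis-divinylcyclopropane 12, which undergoes a boat-shaped [3,3]-sigmatropic (Cope) ring expansion that breaks C6–C8, makes C1–C10 and leaves the C5 enol acetate and the C8 silyl enol ether as the skipped diene. The closest known reaction type is the gold-catalysed propargylic ester migration/diene cyclopropanation/Cope sequence, a formal (4+3) annulation that is also known with rhodium vinylcarbenoids. The three-membered ring closes by (2+1) carbene transfer and the seven-membered ring by sigmatropic expansion of it, so no direct seven-ring closure is required. C7 keeps the configuration set by stereospecific addition to the (Z)-enol ether (CH2CO2Me anti to both alkenyl groups); C1 follows from the (Z)-enol acetate, whose dioxanyl group points outward in the boat and ends cis to the C7 substituent; C10 follows from the (Z)-propenyl group, whose methyl points inward and ends trans to both. The step needs site selectivity for C7=C8 over C9=C10 (secured by the C8 siloxy donor, which polarises the diene so that C6 bonds to C7), cis-divinyl selectivity (endo preference of alkenylcarbenoids, and the propenyl group sits on the less hindered face of C8) and facial selectivity, which the chiral bisphosphine digold catalyst must impose; since C2 is already fixed, the wrong facial isomer is a separable diastereomer.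

**Step 8**
Reactants: 13 (cycloheptadiene from step 7)
Product: 14 methyl 2-[3-acetoxy-5-methyl-7-oxo-4-[(2S,4S)-2-phenyl-1,3-dioxan-4-yl]cyclohept-2-en-1-yl]acetate
Conditions: HF·pyridine, pyridine, THF, 0 °C
Reagents that add atoms: none
Why: Buffered fluoride cleaves the silyl enol ether to the C8 ketone with protonation at C9, while the enol acetate, ester and acetal should survive and the buffered medium should limit epimerisation at C7 or migration of the beta,gamma-alkene.

**Step 9**
Reactants: 14 (C8 ketone)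
Product: 16 cis-fused lactone 5-acetoxy-7-methyl-6-[(2S,4S)-2-phenyl-1,3-dioxan-4-yl]-3,3a,6,7,8,8a-hexahydro-2H-cyclohepta[b]furan-2-one (H-7 and H-8 cis), via cis-hydroxy ester 15 (not isolated)
Conditions: LiBH(s-Bu)3, THF, −78 °C; AcOH quench at −78 °C; then pyridinium p-toluenesulfonate (cat.), PhH, 50 °C
Reagents that add atoms: none
Why: The bulky hydride should attack the C8 ketone anti to the adjacent C7 CH2CO2Me group (substrate control, giving the C8 oxygen cis to that chain); the acidic quench avoids free methoxide, which would cleave the enol acetate, and acid-catalysed 5-exo-trig lactonisation then closes the cis-fused gamma-lactone.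

**Step 10**
Reactants: 16 (enol acetate lactone)
Product: 18 C5 alkenyl triflate of the lactone (C5=C6 retained), via potassium enolate 17 (not isolated)
Conditions: KOt-Bu (1.05 equiv), THF, −78 °C; then PhNTf2, −78 → 0 °C
Reagents that add atoms: N-phenylbis(trifluoromethanesulfonimide), O=S(=O)(N(c1ccccc1)S(=O)(=O)C(F)(F)F)C(F)(F)F
Why: tert-Butoxide attacks the activated acetyl group of the enol acetate much faster than the lactone and releases the regiodefined C5–C6 potassium enolate without a proton source for equilibration, and O-sulfonylation fixes the C5=C6 position as the triflate.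

**Step 11**
Reactants: 18 (alkenyl triflate)
Product: 19 5,7-dimethyl-6-[(2S,4S)-2-phenyl-1,3-dioxan-4-yl]-3,3a,6,7,8,8a-hexahydro-2H-cyclohepta[b]furan-2-one (cis-fused)
Conditions: MeZnCl, Pd(PPh3)4 (cat.), THF, rt → 40 °C
Reagents that add atoms: methylzinc chloride, C[Zn]Cl
Why: Negishi coupling on zerovalent palladium replaces the triflate by the C15 methyl with retention of the C5=C6 position and should tolerate the lactone and the acetal.

**Step 12**
Reactants: 19 (lactone)
Product: 23 alpha-methylene lactone 5,7-dimethyl-3-methylidene-6-[(2S,4S)-2-phenyl-1,3-dioxan-4-yl]-3,3a,6,7,8,8a-hexahydro-2H-cyclohepta[b]furan-2-one, via lithium lactone enolate 20 (not isolated), via Mannich base 21 (not isolated), via trimethylammonium iodide 22 (not isolated)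
Conditions: LiN(SiMe3)2, THF, −78 °C; CH2=NMe2+ I−, −78 °C → rt; then MeI, MeOH, rt; then aq. NaHCO3, CH2Cl2, rt
Reagents that add atoms: N,N-dimethylmethyleneiminium iodide (Eschenmoser's salt), C=[N+](C)C.[I-]
Why: Mannich reaction of the lactone enolate, N-methylation and base-induced elimination of trimethylamine is the standard alpha-methylenation of gamma-lactones; it creates no stereocentre and is placed before the base-sensitive esters are introduced.

**Step 13**
Reactants: 23 (alpha-methylene lactone acetal)
Product: 24 diol 6-[(1S)-1,3-dihydroxypropyl]-5,7-dimethyl-3-methylidene-3,3a,6,7,8,8a-hexahydro-2H-cyclohepta[b]furan-2-one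
Conditions: AcOH/H2O (4:1), 50 °C
Reagents that add atoms: none
Why: Mild acid hydrolysis of the benzylidene acetal frees the C2 and C4 hydroxyls and should leave the lactone and both alkenes untouched.

**Step 14**
Reactants: 24 (diol)
Product: 25 primary acetate 3-[(3aR,6S,7R,8aR)-5,7-dimethyl-3-methylidene-2-oxo-3,3a,6,7,8,8a-hexahydro-2H-cyclohepta[b]furan-6-yl]-3-hydroxypropyl acetate (C2 is S)
Conditions: AcCl, 2,4,6-collidine, CH2Cl2, −78 °C
Reagents that add atoms: acetyl chloride, CC(=O)Cl
Why: Acylation with acetyl chloride and a hindered pyridine at low temperature should select the primary C4 hydroxyl over the secondary C2 hydroxyl, which is flanked by the ring.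

**Step 15**
Reactants: 25 (hydroxy acetate); 26 angelic acid [(2Z)-2-methylbut-2-enoic acid]
Product: 27 target, (3aR,6S,7R,8aR)-6-[(1S)-3-acetoxy-1-{[(2Z)-2-methylbut-2-enoyl]oxy}propyl]-5,7-dimethyl-3-methylidene-3,3a,6,7,8,8a-hexahydro-2H-cyclohepta[b]furan-2-one
Conditions: 2,4,6-trichlorobenzoyl chloride, Et3N, PhMe, rt; then 25, 80 °C
Reagents that add atoms: none
Why: Mixed-anhydride (Yamaguchi-type) acylation without a nucleophilic pyridine catalyst should esterify the hindered secondary alcohol while avoiding the addition–elimination pathway that isomerises angelates to tiglates.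

**Compound list**
1 | (S)-butane-1,2,4-triol | OCC[C@H](O)CO | starting material
2 | [(2S,4S)-2-phenyl-1,3-dioxan-4-yl]methanol | OC[C@@H]1CCO[C@H](c2ccccc2)O1 | intermediate
3 | (2S,4S)-2-phenyl-1,3-dioxane-4-carbaldehyde | O=C[C@@H]1CCO[C@H](c2ccccc2)O1 | intermediate
4 | bromomagnesium 1-[(2S,4S)-2-phenyl-1,3-dioxan-4-yl]prop-2-yn-1-olate (both carbinol epimers) | C#CC(O[Mg]Br)[C@@H]1CCO[C@H](c2ccccc2)O1 | intermediate
5 | 1-[(2S,4S)-2-phenyl-1,3-dioxan-4-yl]prop-2-yn-1-yl acetate (both carbinol epimers) | C#CC(OC(C)=O)[C@@H]1CCO[C@H](c2ccccc2)O1 | intermediate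
6 | methyl 4-chloro-4-oxobutanoate | COC(=O)CCC(=O)Cl | starting material
7 | propyne | CC#C | starting material
8 | methyl 4-oxohept-5-ynoate | COC(=O)CCC(=O)C#CC | intermediate
9 | methyl (5Z)-4-oxohept-5-enoate | COC(=O)CCC(=O)/C=C\C | intermediate
10 | methyl (3Z,5Z)-4-[(tert-butyldimethylsilyl)oxy]hepta-3,5-dienoate | COC(=O)C/C=C(\O[Si](C)(C)C(C)(C)C)/C=C\C | intermediate
11 | cationic gold (Z)-2-acetoxy-3-[(2S,4S)-2-phenyl-1,3-dioxan-4-yl]prop-2-enylidene complex (phosphine on gold not drawn) | [Au+]=C/C(OC(C)=O)=C/[C@@H]1CCO[C@H](c2ccccc2)O1 | intermediate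
12 | methyl 2-{2-[(Z)-1-acetoxy-2-(2-phenyl-1,3-dioxan-4-yl)ethenyl]-3-[(Z)-prop-1-enyl]-3-(tert-butyldimethylsilyloxy)cyclopropyl}acetate (alkenyl groups cis, CH2CO2Me trans to both) | COC(=O)C[C@H]1[C@H](/C(OC(C)=O)=C/[C@@H]2CCO[C@H](c3ccccc3)O2)[C@]1(O[Si](C)(C)C(C)(C)C)/C=C\C | intermediate
13 | methyl 2-[3-acetoxy-5-methyl-4-[(2S,4S)-2-phenyl-1,3-dioxan-4-yl]-7-(tert-butyldimethylsilyloxy)cyclohepta-2,6-dien-1-yl]acetate (C7/C1 substituents cis, C10 methyl trans) | COC(=O)C[C@H]1C=C(OC(C)=O)[C@@H]([C@@H]2CCO[C@H](c3ccccc3)O2)[C@H](C)C=C1O[Si](C)(C)C(C)(C)C | intermediate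
14 | methyl 2-[3-acetoxy-5-methyl-7-oxo-4-[(2S,4S)-2-phenyl-1,3-dioxan-4-yl]cyclohept-2-en-1-yl]acetate | COC(=O)C[C@H]1C=C(OC(C)=O)[C@@H]([C@@H]2CCO[C@H](c3ccccc3)O2)[C@H](C)CC1=O | intermediate
15 | methyl 2-[3-acetoxy-7-hydroxy-5-methyl-4-[(2S,4S)-2-phenyl-1,3-dioxan-4-yl]cyclohept-2-en-1-yl]acetate (hydroxyl cis to the acetate chain) | COC(=O)C[C@H]1C=C(OC(C)=O)[C@@H]([C@@H]2CCO[C@H](c3ccccc3)O2)[C@H](C)C[C@H]1O | intermediate
16 | cis-fused 5-acetoxy-7-methyl-6-[(2S,4S)-2-phenyl-1,3-dioxan-4-yl]-3,3a,6,7,8,8a-hexahydro-2H-cyclohepta[b]furan-2-one | O=C1C[C@H]2C=C(OC(C)=O)[C@@H]([C@@H]3CCO[C@H](c4ccccc4)O3)[C@H](C)C[C@H]2O1 | intermediate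
17 | potassium C5–C6 enolate of the lactone | O=C1C[C@H]2C=C(O[K])[C@@H]([C@@H]3CCO[C@H](c4ccccc4)O3)[C@H](C)C[C@H]2O1 | intermediate
18 | C5 alkenyl trifluoromethanesulfonate of the lactone | O=C1C[C@H]2C=C(OS(=O)(=O)C(F)(F)F)[C@@H]([C@@H]3CCO[C@H](c4ccccc4)O3)[C@H](C)C[C@H]2O1 | intermediate
19 | cis-fused 5,7-dimethyl-6-[(2S,4S)-2-phenyl-1,3-dioxan-4-yl]-3,3a,6,7,8,8a-hexahydro-2H-cyclohepta[b]furan-2-one | O=C1C[C@H]2C=C(C)[C@@H]([C@@H]3CCO[C@H](c4ccccc4)O3)[C@H](C)C[C@H]2O1 | intermediate
20 | lithium enolate of lactone 19 | [Li]OC1=C[C@H]2C=C(C)[C@@H]([C@@H]3CCO[C@H](c4ccccc4)O3)[C@H](C)C[C@H]2O1 | intermediate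
21 | 3-[(dimethylamino)methyl] lactone (Mannich base, C11 epimers) | CN(C)CC1C(=O)O[C@@H]2C[C@@H](C)[C@H]([C@@H]3CCO[C@H](c4ccccc4)O3)C(C)=C[C@H]12 | intermediate
22 | 3-[(trimethylammonio)methyl] lactone iodide | C[N+](C)(C)CC1C(=O)O[C@@H]2C[C@@H](C)[C@H]([C@@H]3CCO[C@H](c4ccccc4)O3)C(C)=C[C@H]12.[I-] | intermediate
23 | 5,7-dimethyl-3-methylidene-6-[(2S,4S)-2-phenyl-1,3-dioxan-4-yl]-3,3a,6,7,8,8a-hexahydro-2H-cyclohepta[b]furan-2-one | C=C1C(=O)O[C@@H]2C[C@@H](C)[C@H]([C@@H]3CCO[C@H](c4ccccc4)O3)C(C)=C[C@H]12 | intermediate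
24 | 6-[(1S)-1,3-dihydroxypropyl]-5,7-dimethyl-3-methylidene-3,3a,6,7,8,8a-hexahydro-2H-cyclohepta[b]furan-2-one | C=C1C(=O)O[C@@H]2C[C@@H](C)[C@H]([C@H](CCO)O)C(C)=C[C@H]12 | intermediate
25 | (3S)-3-[(3aR,6S,7R,8aR)-5,7-dimethyl-3-methylidene-2-oxo-3,3a,6,7,8,8a-hexahydro-2H-cyclohepta[b]furan-6-yl]-3-hydroxypropyl acetate | C=C1C(=O)O[C@@H]2C[C@@H](C)[C@H]([C@H](CCOC(C)=O)O)C(C)=C[C@H]12 | intermediate
26 | angelic acid, (2Z)-2-methylbut-2-enoic acid | C/C=C(/C)C(=O)O | starting material
27 | (3aR,6S,7R,8aR)-6-[(1S)-3-acetoxy-1-{[(2Z)-2-methylbut-2-enoyl]oxy}propyl]-5,7-dimethyl-3-methylidene-3,3a,6,7,8,8a-hexahydro-2H-cyclohepta[b]furan-2-one | C=C1C(=O)O[C@@H]2C[C@@H](C)[C@H]([C@H](CCOC(C)=O)OC(=O)/C(C)=C\C)C(C)=C[C@H]12 | target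

**Step count.** Total: 15 steps. Longest linear sequence: 12 steps (steps 1–3 and 7–15, or steps 4–6 and 7–15).

**Steps most likely to fail**

1. Step 7. What may go wrong: bond formation between the carbenoid and the electron-rich silyl enol ether may become stepwise, giving five-ring (3+2) closure or loss of cis-divinyl selectivity. The boat Cope rearrangement with the inward C10 methyl may be slow, so that Z-to-E isomerisation of the propenyl group competes. Facial control by the catalyst may be poor. Fallback (sets out from 6 and 5, returns at 14): the C10 methyl is left out of the annulation and added afterwards under substrate control. Acid chloride 6 is coupled with tributyl(vinyl)stannane (PdCl2(PPh3)2 cat., Stille acylation) to methyl 4-oxohex-5-enoate F1, which is silylated (TBSOTf, Et3N, −78 °C) to methyl (3Z)-4-[(tert-butyldimethylsilyl)oxy]hexa-3,5-dienoate F2. F2 and 5 under the gold conditions of step 7 (ligand enantiomer chosen for product F3) should give, already at room temperature because no substituent points inward in the boat, the 10-unsubstituted cycloheptadiene F3. Saegusa–Ito oxidation (Pd(OAc)2, MeCN) converts its C8 silyl enol ether into the C9=C10 enone, cycloheptadienone F4. Conjugate addition of Me2CuLi (Et2O, −78 °C, aqueous work-up) should deliver the methyl group to C10 anti to the neighbouring C1 dioxanyl group and return ketone 14.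

2. Step 9. What may go wrong: hydride delivery syn to the C7 side chain (approach governed by the C10 methyl instead), which places the C8 hydroxyl trans and prevents cis-lactonisation. Fallback (sets out from 14, returns at 16): the trans alcohol is used and the centre is inverted during ring closure. The trans-hydroxy ester F5 (from 14 with whichever hydride gives it cleanly, for example NaBH4/CeCl3, MeOH, −78 °C) is converted with MsCl/Et3N into the mesylate F6. Heating F6 in toluene with 2,6-lutidine should let the ester carbonyl oxygen displace the mesylate by 5-exo-tet attack with inversion; loss of the O-methyl group then gives cis-lactone 16.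

3. Step 15. What may go wrong: slow acylation of the hindered C2 hydroxyl, geometric isomerisation of the angeloyl group to tigloyl under base and heat, or amine addition to the alpha-methylene lactone. Fallback (sets out from 25, returns at 27): the Z-alkene is built on the ester. Alcohol 25 is acylated with 2-[bis(2,2,2-trifluoroethoxy)phosphoryl]propanoic acid (DCC, DMAP, CH2Cl2) to the phosphonopropanoate F7. Still–Gennari olefination of F7 with acetaldehyde (KN(SiMe3)2, 18-crown-6, THF, −78 °C) should give the (Z)-2-methylbut-2-enoate 27.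

**Further compounds**
F1 | step 7 | methyl 4-oxohex-5-enoate | COC(=O)CCC(=O)C=C
F2 | step 7 | methyl (3Z)-4-[(tert-butyldimethylsilyl)oxy]hexa-3,5-dienoate | COC(=O)C/C=C(\O[Si](C)(C)C(C)(C)C)C=C
F3 | step 7 | methyl 2-[3-acetoxy-4-[(2S,4S)-2-phenyl-1,3-dioxan-4-yl]-7-(tert-butyldimethylsilyloxy)cyclohepta-2,6-dien-1-yl]acetate (substituents cis) | COC(=O)C[C@H]1C=C(OC(C)=O)[C@@H]([C@@H]2CCO[C@H](c3ccccc3)O2)CC=C1O[Si](C)(C)C(C)(C)C
F4 | step 7 | methyl 2-[3-acetoxy-7-oxo-4-[(2S,4S)-2-phenyl-1,3-dioxan-4-yl]cyclohepta-2,5-dien-1-yl]acetate | COC(=O)C[C@H]1C=C(OC(C)=O)[C@@H]([C@@H]2CCO[C@H](c3ccccc3)O2)C=CC1=O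
F5 | step 9 | methyl 2-[3-acetoxy-7-hydroxy-5-methyl-4-[(2S,4S)-2-phenyl-1,3-dioxan-4-yl]cyclohept-2-en-1-yl]acetate (hydroxyl trans to the acetate chain) | COC(=O)C[C@H]1C=C(OC(C)=O)[C@@H]([C@@H]2CCO[C@H](c3ccccc3)O2)[C@H](C)C[C@@H]1O
F6 | step 9 | methanesulfonate of F5 | COC(=O)C[C@H]1C=C(OC(C)=O)[C@@H]([C@@H]2CCO[C@H](c3ccccc3)O2)[C@H](C)C[C@@H]1OS(C)(=O)=O
F7 | step 15 | 2-[bis(2,2,2-trifluoroethoxy)phosphoryl]propanoate of 25 | C=C1C(=O)O[C@@H]2C[C@@H](C)[C@H]([C@H](CCOC(C)=O)OC(=O)C(C)P(=O)(OCC(F)(F)F)OCC(F)(F)F)C(C)=C[C@H]12
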